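**Assumptions**
- The target is the C2-symmetric all-(R) 2,6-diaryl-3,5-dimethyl-1,4-dioxane. The two aryls are trans to each other, the two methyls are trans to each other, and each aryl is trans to its neighbouring methyl.
- The final oxa-1,6-cyclisation is assumed to be kinetically controlled. As in base-mediated oxa-Michael ring closures, axial attack should give the 2,6-trans ring. I found no direct precedent for this substrate, so it is the main risk.

**Retrosynthesis**
1. The dioxane ring is closed last. A fluoride-triggered p-quinone methide is captured by the pendant benzylic alkoxide (oxa-1,6-addition), and this sets the second benzylic centre.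
2. The C2-symmetric acyclic diol comes from two chelation-controlled aryl-Grignard additions to (R,R)-2,2'-oxydipropanal. That dialdehyde is built from ethyl (S)- and (R)-lactate, which set both methyl-bearing centres.
3. The two biaryl bonds are made by Suzuki coupling of a bis-boronate with a 4-allyl-2,6-dibromophenol silyl ether.
4. That allylphenol comes from 2,6-dibromophenol by O-allylation and para-Claisen rearrangement (Claisen then Cope). Both ortho positions are blocked by bromine, so the allyl group ends up para.

---

**Step 1**
Reactants: 1, ethyl (S)-lactate (1 equiv)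
Product: 2, ethyl (S)-2-(triflyloxy)propanoate
Conditions: Tf2O (1.1 equiv), 2,6-lutidine, CH2Cl2, −20 °C → 0 °C; use crude
Reagents that add atoms: triflic anhydride, O=S(=O)(OS(=O)(=O)C(F)(F)F)C(F)(F)F
Why: O-Sulfonylation keeps the C–O bond, so the configuration is retained and the product is an α-ester triflate that is a strong SN2 electrophile.

**Step 2**
Reactants: 2, ethyl (S)-2-(triflyloxy)propanoate (1 equiv); 3, ethyl (R)-lactate (1.2 equiv)
Product: 4, diethyl (2R,2'R)-2,2'-oxydipropanoate
Conditions: 2,6-di-tert-butyl-4-methylpyridine, CH2Cl2, 0 °C → rt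
Reagents that add atoms: none
Why: The hydroxyl of (R)-lactate displaces the triflate by SN2 with inversion (S → R), while its own centre is untouched, giving the C2-symmetric (R,R) ether (Williamson-type etherification).

**Step 3**
Reactants: 4, diethyl (2R,2'R)-2,2'-oxydipropanoate (1 equiv)
Product: 5, (2R,2'R)-2,2'-oxydipropanal
Conditions: DIBAL-H (2.2 equiv), toluene, −78 °C; cold work-up, use immediately
Reagents that add atoms: none
Why: Low-temperature DIBAL-H partial reduction takes each ester to the aldehyde, and the α-alkoxy aldehydes are configurationally labile, so they are used without purification.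

**Step 4**
Reactants: 6, 2-bromo-4-iodophenol (1 equiv)
Product: 7, tert-butyl(2-bromo-4-iodophenoxy)dimethylsilane
Conditions: TBSCl (1.1 equiv), imidazole, DMF, rt
Reagents that add atoms: TBSCl, CC(C)(C)[Si](C)(C)Cl
Why: Silylation masks the phenol so that an aryl Grignard can be made from the aryl iodide.

**Step 5**
Reactants: 5, (2R,2'R)-2,2'-oxydipropanal (1 equiv); 7, silyl ether of 2-bromo-4-iodophenol (2.6 equiv, converted in situ to its aryl Grignard)
Product: 8, the (R,R,R,R) bis(benzylic) diol
Conditions: 7 + iPrMgCl·LiCl (2.6 equiv), THF, −20 °C (I/Mg exchange); MgBr2·OEt2 (2.6 equiv); then 5 (1 equiv, i.e. 0.38 equiv relative to the aryl Grignard), −78 °C → −20 °C; aqueous NH4Cl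
Reagents that add atoms: none
Why: Selective I/Mg exchange leaves the Br and OTBS intact, and two equivalents of aryl Grignard add, one to each aldehyde. Mg-chelated (Cram-chelate) addition occurs on the face anti to the methyl, which gives the (R)-carbinol at both ends from the (R)-configured α-centres.

**Step 6**
Reactants: 8, bis(benzylic) diol (1 equiv)
Product: 9, the bis(pinacolboronate) diol
Conditions: B2pin2 (2.5 equiv), Pd(dppf)Cl2 (5 mol%), KOAc, 1,4-dioxane, 90 °C
Reagents that add atoms: bis(pinacolato)diboron, CC1(C)OB(OC1(C)C)B1OC(C)(C)C(C)(C)O1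
Why: Miyaura borylation converts each ortho-silyloxy aryl bromide to the boronate, and the free secondary benzylic alcohols and TBS ethers are inert.

**Step 7**
Reactants: 10, 2,6-dibromophenol (1 equiv)
Product: 11, allyl 2,6-dibromophenyl ether
Conditions: allyl bromide (1.2 equiv), K2CO3, acetone, reflux
Reagents that add atoms: allyl bromide, C=CCBr
Why: Williamson O-allylation of the phenoxide.

**Step 8**
Reactants: 11, allyl 2,6-dibromophenyl ether (1 equiv)
Product: 12, 4-allyl-2,6-dibromophenol
Conditions: N,N-diethylaniline, 210 °C (microwave), 1 h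
Reagents that add atoms: none
Why: The aromatic Claisen [3,3] shift puts the allyl group on a bromine-bearing ortho carbon to give a cyclohexadienone. A second [3,3] (Cope) shift moves it to the para carbon, and tautomerisation re-aromatises the ring (para-Claisen, used because both ortho positions are blocked).

**Step 9**
Reactants: 12, 4-allyl-2,6-dibromophenol (1 equiv)
Product: 13, (4-allyl-2,6-dibromophenoxy)(tert-butyl)dimethylsilane
Conditions: TBSCl (1.2 equiv), imidazole, DMF, 50 °C
Reagents that add atoms: TBSCl, CC(C)(C)[Si](C)(C)Cl
Why: Silylation keeps this phenol from being acylated in Step 12 and from interfering in the Suzuki coupling.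

**Step 10**
Reactants: 9, bis(Bpin) diol (1 equiv); 13, silyl-protected dibromide (5 equiv)
Product: 14, the bis-biaryl diol that still carries one Br on each outer ring
Conditions: Pd2(dba)3 (5 mol%), SPhos (20 mol%), K3PO4, toluene/H2O, 100 °C
Reagents that add atoms: none
Why: Suzuki–Miyaura coupling forms both biaryl bonds, and the large excess of dibromide 13 favours mono-arylation of each dibromide so that each outer ring keeps one blocking Br.

**Step 11**
Reactants: 14, bis-biaryl diol (1 equiv)
Product: 15, the debrominated bis(TBS) biaryl diol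
Conditions: Bu3SnH (4 equiv), AIBN (cat.), toluene, 90 °C
Reagents that add atoms: none
Why: Radical hydrodebromination removes the temporary blocking bromines and leaves the allyl groups, silyl ethers and benzylic alcohols untouched.

**Step 12**
Reactants: 15, debrominated diol (1 equiv); acetic anhydride (1.0 equiv)
Product: 16, the mono-acetate at one benzylic alcohol
Conditions: Ac2O (1.0 equiv), Et3N, DMAP (cat.), CH2Cl2, −20 °C; separate from bis-acetate and recovered 15
Reagents that add atoms: acetic anhydride, CC(=O)OC(C)=O
Why: Acylation of the C2-symmetric diol at one of its two equivalent secondary alcohols puts a leaving group on one side only and leaves the other benzylic OH free as the nucleophile.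

**Step 13**
Reactants: 16, mono-acetate (1 equiv)
Product: 17, the target
Conditions: TBAF (6 equiv), THF, 0 °C → rt; NH4Cl work-up; chromatography on Et3N-deactivated silica
Reagents that add atoms: none
Why: Fluoride removes all four aryl TBS groups, and the phenoxide on the acetylated side expels acetate (1,6-elimination) to give a p-quinone methide. The retained (R) benzylic alkoxide then adds 6-exo by oxa-1,6-addition through a chair-like transition state in which the C2 aryl and C3 methyl are equatorial. Axial attack on the quinone methide carbon places the new aryl axial and trans to the retained aryl, which sets that centre as (R); the other three stereocentres are not involved.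

---

**Compound list**

| # | Name | SMILES | Role |
|---|---|---|---|
| 1 | ethyl (S)-lactate | CCOC(=O)[C@H](C)O | starting material |
| 2 | ethyl (S)-2-(triflyloxy)propanoate | CCOC(=O)[C@H](C)OS(=O)(=O)C(F)(F)F | intermediate |
| 3 | ethyl (R)-lactate | CCOC(=O)[C@@H](C)O | starting material |
| 4 | diethyl (2R,2'R)-2,2'-oxydipropanoate | CCOC(=O)[C@@H](C)O[C@H](C)C(=O)OCC | intermediate |
| 5 | (2R,2'R)-2,2'-oxydipropanal | O=C[C@@H](C)O[C@H](C)C=O | intermediate |
| 6 | 2-bromo-4-iodophenol | Oc1ccc(I)cc1Br | starting material |
| 7 | tert-butyl(2-bromo-4-iodophenoxy)dimethylsilane | CC(C)(C)[Si](C)(C)Oc1ccc(I)cc1Br | intermediate |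
| 8 | bis(benzylic) diol, (R,R,R,R) | CC(C)(C)[Si](C)(C)Oc1ccc(cc1Br)[C@@H](O)[C@@H](C)O[C@H](C)[C@H](O)c1ccc(O[Si](C)(C)C(C)(C)C)c(Br)c1 | intermediate |
| 9 | bis(Bpin) diol | CC(C)(C)[Si](C)(C)Oc1ccc(cc1B1OC(C)(C)C(C)(C)O1)[C@@H](O)[C@@H](C)O[C@H](C)[C@H](O)c1ccc(O[Si](C)(C)C(C)(C)C)c(c1)B1OC(C)(C)C(C)(C)O1 | intermediate |
| 10 | 2,6-dibromophenol | Oc1c(Br)cccc1Br | starting material |
| 11 | allyl 2,6-dibromophenyl ether | C=CCOc1c(Br)cccc1Br | intermediate |
| 12 | 4-allyl-2,6-dibromophenol | C=CCc1cc(Br)c(O)c(Br)c1 | intermediate |
| 13 | (4-allyl-2,6-dibromophenoxy)(tert-butyl)dimethylsilane | C=CCc1cc(Br)c(O[Si](C)(C)C(C)(C)C)c(Br)c1 | intermediate |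
| 14 | bis-biaryl diol (Br on outer rings) | CC(C)(C)[Si](C)(C)Oc1ccc(cc1-c1cc(CC=C)cc(Br)c1O[Si](C)(C)C(C)(C)C)[C@@H](O)[C@@H](C)O[C@H](C)[C@H](O)c1ccc(O[Si](C)(C)C(C)(C)C)c(c1)-c1cc(CC=C)cc(Br)c1O[Si](C)(C)C(C)(C)C | intermediate |
| 15 | debrominated bis(TBS) biaryl diol | CC(C)(C)[Si](C)(C)Oc1ccc(cc1-c1cc(CC=C)ccc1O[Si](C)(C)C(C)(C)C)[C@@H](O)[C@@H](C)O[C@H](C)[C@H](O)c1ccc(O[Si](C)(C)C(C)(C)C)c(c1)-c1cc(CC=C)ccc1O[Si](C)(C)C(C)(C)C | intermediate |
| 16 | mono-acetate of 15 | CC(C)(C)[Si](C)(C)Oc1ccc(cc1-c1cc(CC=C)ccc1O[Si](C)(C)C(C)(C)C)[C@@H](OC(C)=O)[C@@H](C)O[C@H](C)[C@H](O)c1ccc(O[Si](C)(C)C(C)(C)C)c(c1)-c1cc(CC=C)ccc1O[Si](C)(C)C(C)(C)C | intermediate |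
| 17 | target | C=CCc1ccc(O)c(-c2cc([C@H]3O[C@H](c4ccc(O)c(-c5cc(CC=C)ccc5O)c4)[C@@H](C)O[C@@H]3C)ccc2O)c1 | target |

**Total steps:** 13.
**Longest linear sequence:** 9 steps (1 → 2 → 4 → 5 → 8 → 9 → 14 → 15 → 16 → 17), counting the coupling with 3 in Step 2.

**Three steps most likely to fail**
1. **Step 13, kinetic oxa-1,6-cyclisation.** It may give the cis-aryl isomer, or fluoride/water may simply hydrolyse the acetate. Fallback: use an SN2 closure instead of the quinone methide. Convert one benzylic OH of 15 to the chloride with inversion (PPh3/NCS, statistical mono-chlorination). Then close with NaH in THF, so that a second inversion gives net retention at that centre, and finish with TBAF.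
2. **Step 5, chelation-controlled bis-addition.** Enolisation, epimerisation or poor diastereoselectivity can occur. Fallback: convert 4 to the bis-Weinreb amide, add the aryl Grignard to give the bis-aryl ketone, and reduce both ketones non-chelatingly with L-Selectride (Felkin), which gives the (R,R) carbinols.
3. **Step 8, para-Claisen of the hindered dibromophenyl ether** (C–Br cleavage or low yield). Fallback: drop the Claisen and brominate commercial 4-allylphenol ortho to OH with NBS to give 2-bromo-4-allylphenol. Protect it as the TBS ether and use it directly in Step 10, which also removes the debromination step.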